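All runs are simulated for substances that don't exist.

Which of the four flasks holds the most D after 30 min, and how much, when the earlier runs stop well short of what teal is asked to do?

| flask | X | temperature | remark | time |
|---|---|---|---|---|
| dusk | 0.025 M | 2 °C | run made earlier |  |
| summer | 0.038 M | 19 °C | run made earlier |  |
| violet | 0.050 M | −5 °C |  | 30 min |
| grey | 0.050 M | 10 °C |  | 30 min |
| teal | 0.050 M | 25 °C |  | 30 min |
| ochre | 0.050 M |  | at −5 °C until 10 min, from then on at 25 °C | 30 min |

| run | time / min | D / % | X / % |
|---|---|---|---|
| dusk | 3.00 | 0 | 84.1 |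
| dusk | 8.00 | 2.8 | 64.1 |
| dusk | 15.0 | 6.0 | 41.5 |
| dusk | 25.0 | 6.8 | 30.5 |
| summer | 0.667 | 2.6 | 69.4 |
| summer | 1.33 | 1.2 | 51.9 |
| summer | 3.00 | 5.6 | 31.6 |
| summer | 8.00 | 12.9 | 21.8 |

(readings scatter by 1 percentage point)

- the flask that comes out highest in amount of D, in percent of the X charged, or "all alike" when all lie within 1.5 percentage points (violet / grey / teal / ochre / all alike)
- D at the end, in percent of the X charged, violet
- D at the end, in percent of the X charged, grey
- D at the end, in percent of the X charged, teal
- D at the end, in percent of the X charged, ochre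

Teal looks like the close relative of the summer run, at 25 °C against 19 °C, but I don't compare them by temperature. The first two readings of [X] give an early fall constant of 0.0543 min⁻¹ in dusk and 0.438 min⁻¹ in summer. I take this fall as first order, which is an assumption, since the charges differ too. The count of turnovers, that constant times the time in the flask, is 3.51 at summer's last reading.

With the logarithm of the constant running straight in temperature, teal gets 0.916 min⁻¹, twice summer's. It also runs 30 min instead of 8.00 min, so by this count it ends at 27.5 turnovers, more than at any reading of either run. Grey, with 0.145 min⁻¹, ends at 4.35, so on this count grey, not teal, is summer's neighbour. By the same count ochre stands at 18.5 and violet at 0.690.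

Summer's last reading gives 3.68% of D per turnover, and dusk's gives 5.01%, which is larger. At summer's yield per turnover my own reckoning is 16.0% for grey and 2.54% for violet. For teal the same rule prints 101%, above the whole charge, and the yield per turnover already reads lower in summer than in dusk, so I refuse that figure as an estimate. I give no number for teal or ochre, and I leave the top place open.

The forecast, “assumed first order despite the different concentrations”, names teal as highest, with violet 3.8%, grey 25%, teal 55% and ochre 41%. For grey it stands above my figure.

The flask highest in D is grey: violet 2.31%, grey 14.9%, teal 8.37%, ochre 9.26%.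

    X ⇌ E (K = 1.70, k = 0.0190 s⁻¹, Ea = 91.0 kJ mol⁻¹, ΔH = −27.0 kJ mol⁻¹)
    E ⇌ D (K = 0.310, k = 0.00220 s⁻¹, Ea = 77.0 kJ mol⁻¹, ΔH = −2.00 kJ mol⁻¹)
    X ⇌ Z (K = 3.30, k = 0.00240 s⁻¹, Ea = 86.0 kJ mol⁻¹, ΔH = 3.00 kJ mol⁻¹)
    D ⇌ L (K = 0.630, k = 2.50 × 10⁻⁴ s⁻¹, Ea = 101 kJ mol⁻¹, ΔH = −54.0 kJ mol⁻¹)
    (constants at 25 °C)

In teal, D goes from 10.1% at 15.0 min to 8.37% at 30.0 min while Z climbs from 37.8% to 45.9%, the pattern of kinetic against thermodynamic control. Grey, at 4.35 turnovers by my count, lies past summer's 3.51 and holds more D than summer's last reading. Grey's charge run at 35 °C, which my count puts at 93.8 turnovers, holds 5.92% of D.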